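Isochromene numbering (C1, O2, C3–C8a) is used. The route reads the pyran ring, with its exocyclic C4a=C5 bond, as the anhydrobase of a 4-methylpyrylium ion. C5 is then a nucleophile, and C5–C6 becomes a Claisen-type disconnection of the carbocycle C4a–C5–C6–C7–C8–C8a. In one operation an alkynone and an enaminone of similar size are joined at C4a–C8a and the pyran closes at O2–C1. C5 is then acylated by the lactone carbonyl C6 of a lactic-acid-derived dioxolanone that already holds quaternary C7. This closes the carbocycle last and unmasks the C7 hydroxyl. Both precursors are open-chain apart from this temporary acetal ring.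

Key step: step 8

Remark: the four groups at the quaternary carbon keep the same spatial arrangement from 9 to 16. Its descriptor reads S in 9–13, R in 14 and 15, and S in 16 only because the ranking of C6 and C8 changes.

Step 1
Reactants: 1 (S)-2-methylbutan-1-ol
Product: 2 (S)-2-methylbutanal
Conditions: TEMPO (1 mol %), KBr (10 mol %), aq. NaOCl buffered with NaHCO3, CH2Cl2, 0 °C; short-path distillation
Reagents that add atoms: none
Why: The oxoammonium-mediated (TEMPO) oxidation stops at the aldehyde, and the buffered two-phase medium at 0 °C should leave the α-stereocentre (future C13) untouched.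

Step 2
Reactants: 2 (S)-2-methylbutanal
Product: 3 (2E,4S)-2,4-dimethylhex-2-enal
Conditions: 2-(triphenylphosphoranylidene)propanal, toluene, 80 °C
Reagents that add atoms: 2-(triphenylphosphoranylidene)propanal, CC(C=O)=P(c1ccccc1)(c1ccccc1)c1ccccc1
Why: Wittig olefination with a stabilised α-branched ylide should give the E-trisubstituted C11=C12 bond under neutral conditions that do not epimerise C13.

Step 3
Reactants: 3 (2E,4S)-2,4-dimethylhex-2-enal
Product: 4 (2E,4E,6S)-N-methoxy-N,4,6-trimethylocta-2,4-dienamide
Conditions: diethyl [2-(methoxy(methyl)amino)-2-oxoethyl]phosphonate, NaH, THF, 0 °C to rt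
Reagents that add atoms: diethyl [2-(methoxy(methyl)amino)-2-oxoethyl]phosphonate, CCOP(=O)(CC(=O)N(C)OC)OCC
Why: Horner–Wadsworth–Emmons olefination of the enal with a preformed stabilised phosphonate anion should set the E-C9=C10 bond and deliver C3 as an N-methoxy-N-methylamide.

Step 4
Reactants: 4 (2E,4E,6S)-N-methoxy-N,4,6-trimethylocta-2,4-dienamide
Product: 5 (5E,7E,9S)-7,9-dimethylundeca-5,7-dien-2-yn-4-one
Conditions: 1-propynylmagnesium bromide, THF, −20 to 0 °C; aq. NH4Cl
Reagents that add atoms: 1-propynylmagnesium bromide, CC#C[Mg]Br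
Why: Acyl substitution of an N-methoxy-N-methylamide by an alkynyl Grignard reagent stops at the ketone because the magnesium chelate survives until work-up, and it installs C4, C4a and C5.

Step 5
Reactants: 6 (R)-lactic acid
Product: 7 (2R,5R)-2-tert-butyl-5-methyl-1,3-dioxolan-4-one
Conditions: pivalaldehyde, TsOH·H2O (cat.), pentane, reflux with water separator; crystallisation from pentane at low temperature
Reagents that add atoms: pivalaldehyde, CC(C)(C)C=O
Why: Acid-catalysed acetalisation should give mainly the cis acetal, and crystallisation should leave the single (2R,5R) isomer, whose new acetal centre stores the chirality of lactic acid (self-regeneration of stereocentres).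

Step 6
Reactants: 7 (2R,5R)-2-tert-butyl-5-methyl-1,3-dioxolan-4-one
Product: 9 (2R,5S)-5-acetyl-2-tert-butyl-5-methyl-1,3-dioxolan-4-one, via lithium enolate 8 (not isolated)
Conditions: LDA (commercial solution), THF, −78 °C; cannulated into acetyl chloride (3 equiv), THF, −78 °C
Reagents that add atoms: acetyl chloride, CC(=O)Cl
Why: Claisen-type C-acylation of the planar enolate should occur on the face anti to tert-butyl, so acetyl replaces hydrogen with retention and the quaternary centre (future C7) is set by the acetal centre, while inverse addition suppresses proton transfer.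

Step 7
Reactants: 9 (2R,5S)-5-acetyl-2-tert-butyl-5-methyl-1,3-dioxolan-4-one
Product: 10 (2R,5S)-2-tert-butyl-5-[(2E)-3-(dimethylamino)prop-2-enoyl]-5-methyl-1,3-dioxolan-4-one
Conditions: N,N-dimethylformamide dimethyl acetal, toluene, 90 °C, methanol distilled off
Reagents that add atoms: N,N-dimethylformamide dimethyl acetal, COC(OC)N(C)C
Why: Amide-acetal condensation at the only enolisable position, the acetyl methyl group (future C8a), should give the E-enaminone and add C1 without a base strong enough to open the hindered lactone.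

Step 8
Reactants: 5 (5E,7E,9S)-7,9-dimethylundeca-5,7-dien-2-yn-4-one; 10 (2R,5S)-2-tert-butyl-5-[(2E)-3-(dimethylamino)prop-2-enoyl]-5-methyl-1,3-dioxolan-4-one
Product: 14 (7R)-3-[(1E,3E,5S)-3,5-dimethylhepta-1,3-dien-1-yl]-7-hydroxy-7-methyl-6H-isochromene-6,8(7H)-dione, via aminodienone 11 (not isolated), via pyrylium acetate 12 (not isolated), via anhydrobase 13 (not isolated)
Conditions: toluene/AcOH 5:1 (0.05 M), N2, 50 °C, then 90 °C
Reagents that add atoms: none
Why: Proposed new method: acetic acid activates alkynone 5 for conjugate addition of the nucleophilic α-carbon C8a of enaminone 10 at C4a (the first stage of a Bohlmann–Rahtz heteroannulation), and because the nitrogen is tertiary the aminodienone 11 cannot become a pyridine but closes through the C3 carbonyl oxygen onto the iminium carbon C1 (6-exo-trig) and loses dimethylamine, held as its acetate salt, to give pyrylium 12. Acetate then removes a proton from the now acidic 4-methyl group, and the exocyclic carbon C5 of anhydrobase 13 attacks the acylal-type lactone carbonyl C6 in a 6-(enolendo)-exo-trig Claisen-type acylation, after which the adduct expels the hemiacetal oxygen, sheds pivalaldehyde and leaves the free C7 hydroxyl. The closest known reaction types are the acid-catalysed one-pot Bohlmann–Rahtz reaction, the formation of pyrylium salts from 5-aminopenta-2,4-dienones and the C-acylation of 4-methylenepyrans by acid chlorides and anhydrides; new are their combination and an activated ester as the acyl donor. No stereocentre is formed, since C7 keeps the configuration fixed in step 6 because none of its four bonds is touched, and C13 is a spectator. The substrate enforces the order of ring closure, because C5–H becomes acidic only once the pyran ring is a pyrylium, and it secures regioselectivity, because C5 is the only nucleophilic carbon and C6 the only acyl carbon it can reach through a six-membered transition state (on the dioxolanone face anti to tert-butyl, where the C8 tether already sits), so the electrophilic C1 never meets a carbon nucleophile. The step also needs the alkynone β-carbon C4a to outcompete the dienone positions C10 and C12 as acceptor, which its sp hybridisation and low steric demand should secure.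

Step 9
Reactants: 14 (7R)-3-[(1E,3E,5S)-3,5-dimethylhepta-1,3-dien-1-yl]-7-hydroxy-7-methyl-6H-isochromene-6,8(7H)-dione
Product: 15 (7R)-3-[(1E,3E,5S)-3,5-dimethylhepta-1,3-dien-1-yl]-7-methyl-6,8-dioxo-7,8-dihydro-6H-isochromen-7-yl acetate
Conditions: Ac2O, Et3N, DMAP (cat.), CH2Cl2, 0 °C to rt
Reagents that add atoms: acetic anhydride, CC(=O)OC(C)=O
Why: DMAP-catalysed acylation should esterify the tertiary C7 alcohol, the only hydroxyl present, without touching its configuration.

Step 10
Reactants: 15 (7R)-3-[(1E,3E,5S)-3,5-dimethylhepta-1,3-dien-1-yl]-7-methyl-6,8-dioxo-7,8-dihydro-6H-isochromen-7-yl acetate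
Product: 16 7-epi-sclerotiorin, (7S)-5-chloro-3-[(1E,3E,5S)-3,5-dimethylhepta-1,3-dien-1-yl]-7-methyl-6,8-dioxo-7,8-dihydro-6H-isochromen-7-yl acetate
Conditions: N-chlorosuccinimide (1.05 equiv), MeCN, 0 °C to rt, dark
Reagents that add atoms: N-chlorosuccinimide, O=C1CCC(=O)N1Cl
Why: Electrophilic chlorination should take place at C5, the terminus of the dienol ether O2–C3=C4–C4a=C5 and the most nucleophilic carbon of the molecule, a type of halogenation known for the azaphilone nucleus.

Compound list
1 | (S)-2-methylbutan-1-ol | CC[C@H](C)CO | starting material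
2 | (S)-2-methylbutanal | CC[C@H](C)C=O | intermediate
3 | (2E,4S)-2,4-dimethylhex-2-enal | CC[C@H](C)/C=C(C)/C=O | intermediate
4 | (2E,4E,6S)-N-methoxy-N,4,6-trimethylocta-2,4-dienamide | CC[C@H](C)/C=C(C)/C=C/C(=O)N(C)OC | intermediate
5 | (5E,7E,9S)-7,9-dimethylundeca-5,7-dien-2-yn-4-one | CC[C@H](C)/C=C(C)/C=C/C(=O)C#CC | intermediate
6 | (R)-lactic acid | C[C@@H](O)C(=O)O | starting material
7 | (2R,5R)-2-tert-butyl-5-methyl-1,3-dioxolan-4-one | C[C@H]1O[C@@H](C(C)(C)C)OC1=O | intermediate
8 | lithium (2R)-2-tert-butyl-5-methyl-1,3-dioxol-4-olate (enolate of 7, not isolated) | CC1=C([O-])O[C@H](C(C)(C)C)O1.[Li+] | intermediate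
9 | (2R,5S)-5-acetyl-2-tert-butyl-5-methyl-1,3-dioxolan-4-one | CC(=O)[C@]1(C)O[C@@H](C(C)(C)C)OC1=O | intermediate
10 | (2R,5S)-2-tert-butyl-5-[(2E)-3-(dimethylamino)prop-2-enoyl]-5-methyl-1,3-dioxolan-4-one | CN(C)/C=C/C(=O)[C@]1(C)O[C@@H](C(C)(C)C)OC1=O | intermediate
11 | (2R,5S)-2-tert-butyl-5-{(6E,8E,10S)-2-[(dimethylamino)methylidene]-3,8,10-trimethyl-5-oxododeca-3,6,8-trienoyl}-5-methyl-1,3-dioxolan-4-one (open-chain aminodienone; C4=C4a and C8a=C1 geometries labile; not isolated) | CC[C@H](C)/C=C(C)/C=C/C(=O)C=C(C)C(=CN(C)C)C(=O)[C@]1(C)O[C@@H](C(C)(C)C)OC1=O | intermediate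
12 | 5-{[(2R,4S)-2-tert-butyl-4-methyl-5-oxo-1,3-dioxolan-4-yl]carbonyl}-2-[(1E,3E,5S)-3,5-dimethylhepta-1,3-dien-1-yl]-4-methylpyrylium acetate (not isolated) | CC[C@H](C)/C=C(C)/C=C/c1cc(C)c(c[o+]1)C(=O)[C@]2(C)O[C@@H](C(C)(C)C)OC2=O.CC(=O)[O-] | intermediate
13 | [(2R,4S)-2-tert-butyl-4-methyl-5-oxo-1,3-dioxolan-4-yl]{6-[(1E,3E,5S)-3,5-dimethylhepta-1,3-dien-1-yl]-4-methylidene-4H-pyran-3-yl}methanone (anhydrobase, not isolated) | CC[C@H](C)/C=C(C)/C=C/C1=CC(=C)C(=CO1)C(=O)[C@]2(C)O[C@@H](C(C)(C)C)OC2=O | intermediate
14 | (7R)-3-[(1E,3E,5S)-3,5-dimethylhepta-1,3-dien-1-yl]-7-hydroxy-7-methyl-6H-isochromene-6,8(7H)-dione | CC[C@H](C)/C=C(C)/C=C/C1=CC2=CC(=O)[C@@](C)(O)C(=O)C2=CO1 | intermediate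
15 | (7R)-3-[(1E,3E,5S)-3,5-dimethylhepta-1,3-dien-1-yl]-7-methyl-6,8-dioxo-7,8-dihydro-6H-isochromen-7-yl acetate | CC[C@H](C)/C=C(C)/C=C/C1=CC2=CC(=O)[C@@](C)(OC(C)=O)C(=O)C2=CO1 | intermediate
16 | 7-epi-sclerotiorin | CC[C@H](C)/C=C(C)/C=C/C1=CC2=C(Cl)C(=O)[C@@](C)(OC(C)=O)C(=O)C2=CO1 | target

Total step count: 10. Longest linear sequence: 7 (steps 1–4 and 8–10).

Steps most likely to fail

Step 8. Several things may go wrong here:
- The tertiary enaminone may add too slowly to the β-methyl alkynone.
- The neutral anhydrobase may not transfer onto an ester-level acyl donor and may self-condense instead.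
- Prolonged life of the pyrylium ion may allow vinylogous deprotonation along the dienyl chain and erode C13.

The fallback sets out from 10 and 3 and comes back at 15. It makes the pyran first as a γ-pyrone and closes the carbocycle by a sulfur-tethered olefination. Enaminone 10 is opened at the lactone carbonyl with MeLi (THF, −78 °C) and the alkoxide is trapped with Ac2O to give the methyl ketone acetate F1. Enal 3 is converted by Horner–Wadsworth–Emmons reaction with diethyl [(2,2-dimethyl-4-oxo-4H-1,3-dioxin-6-yl)methyl]phosphonate into the dienyl dioxinone F2. Thermolysis of F2 in toluene at 110 °C in the presence of F1 (acylketene capture by the enaminone, loss of dimethylamine) should give the 3-acyl-γ-pyrone F3. Treatment with 2,4-bis(4-methoxyphenyl)-1,3,2,4-dithiadiphosphetane 2,4-disulfide converts F3 at its most electron-rich carbonyl into the pyran-4-thione F4. Iodine joins the thione sulfur to C5, the only enolisable ketone carbon, to give the seven-membered 4-(alkylthio)pyrylium iodide F5. Et3N and PPh3 then trigger an Eschenmoser sulfide contraction that turns the thia-bridge into the C4a=C5 bond of 15. The bridge keeps C5 away from C1.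

Step 6. O-acylation, proton transfer from acetyl chloride or from the product to the enolate, and self-condensation of the enolate may erode the C-acylation. The fallback sets out from 7 and comes back at 9. Enolate 8 is added to acetaldehyde (aldol addition, again anti to tert-butyl) to give the carbinol F6, whose carbinol configuration is irrelevant. This is oxidised with 1,1,1-triacetoxy-1,1-dihydro-1,2-benziodoxol-3(1H)-one in CH2Cl2.

Step 10. Chlorination of the electron-rich dienyl chain or over-chlorination may compete with attack at C5. The fallback sets out from 4 and 10 and comes back at 16, bringing the chlorine in with the alkyne. Amide 4 is treated with lithiated 3-chloroprop-1-yne (n-BuLi, THF, −78 °C) to give the chloroalkynone F7. Under the conditions of step 8, F7 and 10 should give the 5-chloro alcohol F8 through a chloromethylene anhydrobase. Acetylation as in step 9 then gives 16.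

Further compounds
F1 | step 8 | (3R,5E)-6-(dimethylamino)-3-methyl-2,4-dioxohex-5-en-3-yl acetate | CN(C)/C=C/C(=O)[C@](C)(OC(C)=O)C(C)=O
F2 | step 8 | 6-[(1E,3E,5S)-3,5-dimethylhepta-1,3-dien-1-yl]-2,2-dimethyl-4H-1,3-dioxin-4-one | CC[C@H](C)/C=C(C)/C=C/C1=CC(=O)OC(C)(C)O1
F3 | step 8 | (2R)-1-{6-[(1E,3E,5S)-3,5-dimethylhepta-1,3-dien-1-yl]-4-oxo-4H-pyran-3-yl}-2-methyl-1,3-dioxobutan-2-yl acetate | CC[C@H](C)/C=C(C)/C=C/C1=CC(=O)C(=CO1)C(=O)[C@](C)(OC(C)=O)C(C)=O
F4 | step 8 | (2R)-1-{6-[(1E,3E,5S)-3,5-dimethylhepta-1,3-dien-1-yl]-4-thioxo-4H-pyran-3-yl}-2-methyl-1,3-dioxobutan-2-yl acetate | CC[C@H](C)/C=C(C)/C=C/C1=CC(=S)C(=CO1)C(=O)[C@](C)(OC(C)=O)C(C)=O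
F5 | step 8 | bicyclic 4-(alkylthio)pyrylium iodide with a C4a–S–C5H2 bridge, ketones at C6 and C8, (S)-configured C7 bearing methyl and acetoxy, and the dienyl group at C3 | CC[C@H](C)/C=C(C)/C=C/c1cc2SCC(=O)[C@@](C)(OC(C)=O)C(=O)c2c[o+]1.[I-]
F6 | step 6 | (2R,5S)-2-tert-butyl-5-(1-hydroxyethyl)-5-methyl-1,3-dioxolan-4-one | CC(O)[C@]1(C)O[C@@H](C(C)(C)C)OC1=O
F7 | step 10 | (5E,7E,9S)-1-chloro-7,9-dimethylundeca-5,7-dien-2-yn-4-one | CC[C@H](C)/C=C(C)/C=C/C(=O)C#CCCl
F8 | step 10 | (7S)-5-chloro-3-[(1E,3E,5S)-3,5-dimethylhepta-1,3-dien-1-yl]-7-hydroxy-7-methyl-6H-isochromene-6,8(7H)-dione | CC[C@H](C)/C=C(C)/C=C/C1=CC2=C(Cl)C(=O)[C@@](C)(O)C(=O)C2=CO1
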